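Ring atoms are numbered C1 (stereocentre), C3=C4 (ester on C4), C7=C8 (Z, methyl on C8) and C11=C12 (E, methyl on C12) around the 14-membered ring. The plan opens this ring at C4–C5 and cuts the open chain at C8–C9 and C6–C7. The key step exploits the Z C7=C8 alkene, in which C9 and C6 are cis: a C9 alkylcopper, made from a limonene-derived Grignard reagent that already holds C1 and the 11E alkene, adds syn across propyne, and the alkenylcopper opens oxirane, delivering the C5 alcohol with the 7Z geometry in one flask. A Negishi macrocyclisation at C4–C5 then closes the ring.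

Key step: step 11

Remark 1: the isopropylidene end of the side chain is installed by cross-metathesis after the limonene ring has been cleaved, because a peracid would not distinguish the ring alkene from a prenyl-type alkene.
Remark 2: C3 travels as a TBS ether so that no Lewis-acid-labile group meets Me3Al/Cp2ZrCl2 or MgBr2; methyl bromo(triphenylphosphoranylidene)acetate is taken as a stock reagent (made from methyl (triphenylphosphoranylidene)acetate by bromination and deprotonation).

Step 1
Reactants: 1 (R)-limonene; 2 allyl bromide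
Product: 4 (4R)-4-(hexa-1,5-dien-2-yl)-1-methylcyclohex-1-ene, via 10-lithiolimonene 3 (not isolated)
Conditions: n-BuLi, TMEDA, hexane, rt, 24 h; then 2, THF, −78 °C → rt
Reagents that add atoms: none
Why: Allylic lithiation with n-BuLi·TMEDA should remove a proton selectively from the isopropenyl methyl group, and the symmetrical 2-substituted allyllithium is alkylated by allyl bromide (Wurtz-type coupling) without touching the stereocentre, which stays R.

Step 2
Reactants: 4 (4R)-4-(hexa-1,5-dien-2-yl)-1-methylcyclohex-1-ene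
Product: 5 (4R)-4-(hexa-1,5-dien-2-yl)-1-methyl-7-oxabicyclo[4.1.0]heptane (both epoxide diastereomers)
Conditions: mCPBA (1.0 equiv), NaHCO3, CH2Cl2, 0 °C
Reagents that add atoms: mCPBA, O=C(OO)c1cccc(Cl)c1
Why: Prilezhaev epoxidation should pick the trisubstituted ring alkene, which is much more electron-rich than the 1,1-disubstituted and monosubstituted alkenes; the diastereomer mixture is irrelevant because both epoxide carbons become carbonyl groups.

Step 3
Reactants: 5 (4R)-4-(hexa-1,5-dien-2-yl)-1-methyl-7-oxabicyclo[4.1.0]heptane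
Product: 7 (3R)-3-(hexa-1,5-dien-2-yl)-6-oxoheptanal, via ring diol 6 (not isolated)
Conditions: H5IO6, THF/H2O, 0 °C → rt
Reagents that add atoms: water, O
Why: Acid-mediated hydrolysis of the epoxide gives the 1,2-diol, which periodic acid cleaves at once (Malaprade glycol cleavage), the established way of opening limonene 1,2-oxide to its keto aldehyde; the remaining alkenes are inert to periodate.

Step 4
Reactants: 7 (3R)-3-(hexa-1,5-dien-2-yl)-6-oxoheptanal
Product: 8 (5R)-5-(hexa-1,5-dien-2-yl)-7-hydroxyheptan-2-one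
Conditions: NaBH4 (0.3 equiv), EtOH/CH2Cl2, −78 °C
Reagents that add atoms: none
Why: Chemoselective borohydride reduction: at −78 °C an aldehyde is reduced far faster than a methyl ketone, so only C3 should reach the alcohol level.

Step 5
Reactants: 8 (5R)-5-(hexa-1,5-dien-2-yl)-7-hydroxyheptan-2-one
Product: 9 (5R)-7-[(tert-butyldimethylsilyl)oxy]-5-(hexa-1,5-dien-2-yl)heptan-2-one
Conditions: TBSCl, imidazole, DMF, rt
Reagents that add atoms: TBSCl, CC(C)(C)[Si](C)(C)Cl
Why: Imidazole-promoted silylation of the primary alcohol gives a TBS ether that is stable to amide bases, alanes, Grignard reagents and organocopper reagents.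

Step 6
Reactants: 9 (5R)-7-[(tert-butyldimethylsilyl)oxy]-5-(hexa-1,5-dien-2-yl)heptan-2-one
Product: 10 (5R)-7-[(tert-butyldimethylsilyl)oxy]-5-(6-methylhepta-1,5-dien-2-yl)heptan-2-one
Conditions: 2-methyl-2-butene (excess), RuCl2(=CHPh)(H2IMes)(PCy3) (second-generation Grubbs catalyst, 5 mol %), CH2Cl2, 40 °C
Reagents that add atoms: 2-methyl-2-butene, CC=C(C)C
Why: Olefin cross-metathesis with 2-methyl-2-butene should turn the monosubstituted vinyl group into the isopropylidene terminus, while the α-branched 1,1-disubstituted alkene does not engage the ruthenium carbene and the ketone and silyl ether are spectators.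

Step 7
Reactants: 10 (5R)-7-[(tert-butyldimethylsilyl)oxy]-5-(6-methylhepta-1,5-dien-2-yl)heptan-2-one
Product: 12 tert-butyldimethyl{[(3R)-3-(6-methylhepta-1,5-dien-2-yl)hept-6-yn-1-yl]oxy}silane, via enol phosphate 11 (not isolated)
Conditions: LiN(i-Pr)2 (1.05 equiv), THF, −78 °C; ClP(O)(OEt)2, −78 °C → rt; LiN(i-Pr)2 (2.3 equiv), −78 °C → rt; H2O
Reagents that add atoms: none
Why: Kinetic deprotonation at the methyl group, O-phosphorylation of the enolate and base-induced elimination of diethyl phosphate (the enol phosphate route from methyl ketones to terminal alkynes) should give the C11≡C12 alkyne; the stereocentre is γ to the carbonyl and is not touched.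

Step 8
Reactants: 12 tert-butyldimethyl{[(3R)-3-(6-methylhepta-1,5-dien-2-yl)hept-6-yn-1-yl]oxy}silane; 13 oxirane
Product: 16 (3E,7R)-7-{2-[(tert-butyldimethylsilyl)oxy]ethyl}-4,12-dimethyl-8-methylidenetrideca-3,11-dien-1-ol, via alkenylalane 14 (not isolated), via lithium alkenylalanate 15 (not isolated)
Conditions: Me3Al, Cp2ZrCl2 (25 mol %), CH2Cl2, 0 °C → rt; evaporate, hexane; n-BuLi, 0 °C; 13, THF, 0 °C → rt; aq. KNaC4H4O6 (Rochelle salt)
Reagents that add atoms: trimethylaluminium, C[Al](C)C
Why: Zirconium-catalysed Negishi carboalumination adds methyl and aluminium syn across the terminal alkyne with methyl on the internal carbon C12, and the derived alanate opens oxirane with retention at the alkenyl carbon, which should fix the 11E geometry.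

Step 9
Reactants: 16 (3E,7R)-7-{2-[(tert-butyldimethylsilyl)oxy]ethyl}-4,12-dimethyl-8-methylidenetrideca-3,11-dien-1-ol
Product: 17 (3E,7R)-1-bromo-7-{2-[(tert-butyldimethylsilyl)oxy]ethyl}-4,12-dimethyl-8-methylidenetrideca-3,11-diene
Conditions: CBr4, PPh3, CH2Cl2, 0 °C
Reagents that add atoms: carbon tetrabromide, BrC(Br)(Br)Br
Why: Appel reaction: SN2 displacement of the alkoxyphosphonium group by bromide at the primary carbon, under neutral conditions that the silyl ether and the alkenes tolerate.

Step 10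
Reactants: 17 (3E,7R)-1-bromo-7-{2-[(tert-butyldimethylsilyl)oxy]ethyl}-4,12-dimethyl-8-methylidenetrideca-3,11-diene
Product: 18 [(3E,7R)-7-{2-[(tert-butyldimethylsilyl)oxy]ethyl}-4,12-dimethyl-8-methylidenetrideca-3,11-dien-1-yl]magnesium bromide (titrated ether solution)
Conditions: Mg turnings (activated with BrCH2CH2Br), Et2O, 35 °C → rt
Reagents that add atoms: magnesium, [Mg]
Why: Grignard formation by insertion of magnesium into the primary C–Br bond in diethyl ether, the solvent the carbocupration needs; the silyl ether and unactivated alkenes are inert and the homoallyl reagent keeps its E alkene at or below room temperature.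

Step 11
Reactants: 18 [(3E,7R)-7-{2-[(tert-butyldimethylsilyl)oxy]ethyl}-4,12-dimethyl-8-methylidenetrideca-3,11-dien-1-yl]magnesium bromide; 19 propyne; 13 oxirane
Product: 23 (3Z,7E,11R)-11-{2-[(tert-butyldimethylsilyl)oxy]ethyl}-4,8,16-trimethyl-12-methylideneheptadeca-3,7,15-trien-1-ol, via alkylcopper 20 (not isolated), via alkenylcopper 21 (not isolated), via alkenyl hexynyl cuprate 22 (not isolated)
Conditions: CuBr·SMe2 (1.0 equiv), Et2O/Me2S, −45 °C, 2 h; 19 (2 equiv), −25 °C, 3 h; n-BuC≡CLi, HMPA, −78 °C; 13, −78 → −25 °C; aq. NH4Cl/NH3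
Reagents that add atoms: none
Why: Transmetalation of 18 to CuBr·SMe2 gives alkylcopper 20 (as its MgBr2/Me2S complex), which adds across propyne by a concerted four-centre syn carbocupration, the alkyl group going to the methyl-bearing internal carbon C8 and copper to the terminal carbon C7. The alkenylcopper 21 is configurationally stable at this temperature and, once converted into the mixed hexynyl cuprate 22 in the presence of HMPA, should open oxirane by SN2 attack with retention at the sp2 carbon, so that C9 and C6 end cis (7Z). The closest known reaction type is the Normant carbocupration of terminal alkynes by alkylcopper–magnesium halide reagents followed by electrophilic trapping of the alkenylcopper. No ring is closed and no stereocentre is formed; C1 and the 11E alkene are remote spectators. The step needs alkyl delivery to C8 and stereospecific syn addition: the first is secured by the polarity and steric bias of the terminal alkyne, the second by the concerted mechanism and by keeping the mixture at or below −25 °C, and the primary alkyl group carries only a silyl ether and unactivated alkenes, none of which reacts with monovalent copper reagents.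

Step 12
Reactants: 23 (3Z,7E,11R)-11-{2-[(tert-butyldimethylsilyl)oxy]ethyl}-4,8,16-trimethyl-12-methylideneheptadeca-3,7,15-trien-1-ol
Product: 24 (3Z,7E,11R)-11-{2-[(tert-butyldimethylsilyl)oxy]ethyl}-1-iodo-4,8,16-trimethyl-12-methylideneheptadeca-3,7,15-triene
Conditions: I2, PPh3, imidazole, CH2Cl2, 0 °C
Reagents that add atoms: iodine, II
Why: Appel-type iodination (Garegg–Samuelsson conditions): iodide displaces the alkoxyphosphonium group at the primary C5 by SN2, leaving the TBS ether and the alkenes alone.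

Step 13
Reactants: 24 (3Z,7E,11R)-11-{2-[(tert-butyldimethylsilyl)oxy]ethyl}-1-iodo-4,8,16-trimethyl-12-methylideneheptadeca-3,7,15-triene
Product: 25 (3R,6E,10Z)-13-iodo-6,10-dimethyl-3-(6-methylhepta-1,5-dien-2-yl)trideca-6,10-dien-1-ol
Conditions: HF·pyridine, pyridine, THF, 0 °C → rt
Reagents that add atoms: none
Why: Fluoride-driven desilylation, powered by the strong Si–F bond and buffered by pyridine, should free the C3 alcohol without displacing the primary iodide or isomerising the alkenes.

Step 14
Reactants: 25 (3R,6E,10Z)-13-iodo-6,10-dimethyl-3-(6-methylhepta-1,5-dien-2-yl)trideca-6,10-dien-1-ol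
Product: 26 (3R,6E,10Z)-13-iodo-6,10-dimethyl-3-(6-methylhepta-1,5-dien-2-yl)trideca-6,10-dienal
Conditions: Dess–Martin periodinane, NaHCO3, CH2Cl2, 0 °C → rt
Reagents that add atoms: none
Why: Dess–Martin oxidation gives the C3 aldehyde under neutral conditions; C1 is β to the carbonyl and cannot epimerise by enolisation.

Step 15
Reactants: 26 (3R,6E,10Z)-13-iodo-6,10-dimethyl-3-(6-methylhepta-1,5-dien-2-yl)trideca-6,10-dienal
Product: 27 methyl (2Z,5R,8E,12Z)-2-bromo-15-iodo-8,12-dimethyl-5-(6-methylhepta-1,5-dien-2-yl)pentadeca-2,8,12-trienoate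
Conditions: Ph3P=C(Br)CO2Me, CH2Cl2, rt
Reagents that add atoms: methyl bromo(triphenylphosphoranylidene)acetate, COC(=O)C(Br)=P(c1ccccc1)(c1ccccc1)c1ccccc1
Why: Wittig olefination with the stabilised α-bromo ylide should give mainly the Z α-bromo enoate (C2 chain trans to the ester, cis to bromine), and any E isomer is to be removed by chromatography before the ring is closed.

Step 16
Reactants: 27 methyl (2Z,5R,8E,12Z)-2-bromo-15-iodo-8,12-dimethyl-5-(6-methylhepta-1,5-dien-2-yl)pentadeca-2,8,12-trienoate
Product: 29 methyl (1E,4R,7E,11Z)-7,11-dimethyl-4-(6-methylhepta-1,5-dien-2-yl)cyclotetradeca-1,7,11-triene-1-carboxylate (the target), via alkylzinc iodide 28 (not isolated)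
Conditions: Zn dust (activated with BrCH2CH2Br, Me3SiCl), THF, 35 °C; then syringe-pump addition to PdCl2(dppf) (10 mol %), THF, 60 °C, ca. 1 mM
Reagents that add atoms: none
Why: Zinc should insert into the primary C–I bond and leave the alkenyl bromide, and the alkylzinc iodide then undergoes an intramolecular Negishi coupling in which oxidative addition of zerovalent palladium to the C4–Br bond with retention, transmetalation and reductive elimination close the 14-membered ring at C4–C5 and place C5 cis to C2, as in the target enoate.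

Compound list
1 | (R)-limonene, (4R)-1-methyl-4-(prop-1-en-2-yl)cyclohex-1-ene | C=C(C)[C@H]1CC=C(C)CC1 | starting material
2 | allyl bromide (3-bromoprop-1-ene) | C=CCBr | starting material
3 | 10-lithiolimonene, {2-[(1R)-4-methylcyclohex-3-en-1-yl]prop-2-en-1-yl}lithium | [Li]CC(=C)[C@H]1CC=C(C)CC1 | intermediate
4 | (4R)-4-(hexa-1,5-dien-2-yl)-1-methylcyclohex-1-ene | C=CCCC(=C)[C@H]1CC=C(C)CC1 | intermediate
5 | (4R)-4-(hexa-1,5-dien-2-yl)-1-methyl-7-oxabicyclo[4.1.0]heptane (both epoxide diastereomers) | C=CCCC(=C)[C@H]1CC2OC2(C)CC1 | intermediate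
6 | (4R)-4-(hexa-1,5-dien-2-yl)-1-methylcyclohexane-1,2-diol (diastereomer mixture) | C=CCCC(=C)[C@H]1CC(O)C(C)(O)CC1 | intermediate
7 | (3R)-3-(hexa-1,5-dien-2-yl)-6-oxoheptanal | C=CCCC(=C)[C@@H](CC=O)CCC(C)=O | intermediate
8 | (5R)-5-(hexa-1,5-dien-2-yl)-7-hydroxyheptan-2-one | C=CCCC(=C)[C@@H](CCO)CCC(C)=O | intermediate
9 | (5R)-7-[(tert-butyldimethylsilyl)oxy]-5-(hexa-1,5-dien-2-yl)heptan-2-one | C=CCCC(=C)[C@@H](CCO[Si](C)(C)C(C)(C)C)CCC(C)=O | intermediate
10 | (5R)-7-[(tert-butyldimethylsilyl)oxy]-5-(6-methylhepta-1,5-dien-2-yl)heptan-2-one | CC(C)=CCCC(=C)[C@@H](CCO[Si](C)(C)C(C)(C)C)CCC(C)=O | intermediate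
11 | diethyl (5R)-7-[(tert-butyldimethylsilyl)oxy]-5-(6-methylhepta-1,5-dien-2-yl)hept-1-en-2-yl phosphate | CC(C)=CCCC(=C)[C@@H](CCO[Si](C)(C)C(C)(C)C)CCC(=C)OP(=O)(OCC)OCC | intermediate
12 | tert-butyldimethyl{[(3R)-3-(6-methylhepta-1,5-dien-2-yl)hept-6-yn-1-yl]oxy}silane | CC(C)=CCCC(=C)[C@@H](CCO[Si](C)(C)C(C)(C)C)CCC#C | intermediate
13 | oxirane | C1CO1 | starting material
14 | [(1E,5R)-5-{2-[(tert-butyldimethylsilyl)oxy]ethyl}-2,10-dimethyl-6-methylideneundeca-1,9-dien-1-yl]dimethylalane (Al on C11, cis to the new C12 methyl) | C[Al](C)/C=C(\C)CC[C@H](CCO[Si](C)(C)C(C)(C)C)C(=C)CCC=C(C)C | intermediate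
15 | lithium butyl[(1E,5R)-5-{2-[(tert-butyldimethylsilyl)oxy]ethyl}-2,10-dimethyl-6-methylideneundeca-1,9-dien-1-yl]dimethylalanate | [Li+].CCCC[Al-](C)(C)/C=C(\C)CC[C@H](CCO[Si](C)(C)C(C)(C)C)C(=C)CCC=C(C)C | intermediate
16 | (3E,7R)-7-{2-[(tert-butyldimethylsilyl)oxy]ethyl}-4,12-dimethyl-8-methylidenetrideca-3,11-dien-1-ol | OCC/C=C(\C)CC[C@H](CCO[Si](C)(C)C(C)(C)C)C(=C)CCC=C(C)C | intermediate
17 | (3E,7R)-1-bromo-7-{2-[(tert-butyldimethylsilyl)oxy]ethyl}-4,12-dimethyl-8-methylidenetrideca-3,11-diene | BrCC/C=C(\C)CC[C@H](CCO[Si](C)(C)C(C)(C)C)C(=C)CCC=C(C)C | intermediate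
18 | [(3E,7R)-7-{2-[(tert-butyldimethylsilyl)oxy]ethyl}-4,12-dimethyl-8-methylidenetrideca-3,11-dien-1-yl]magnesium bromide (C9 Grignard reagent) | Br[Mg]CC/C=C(\C)CC[C@H](CCO[Si](C)(C)C(C)(C)C)C(=C)CCC=C(C)C | intermediate
19 | propyne | CC#C | starting material
20 | [(3E,7R)-7-{2-[(tert-butyldimethylsilyl)oxy]ethyl}-4,12-dimethyl-8-methylidenetrideca-3,11-dien-1-yl]copper (as its MgBr2·SMe2 complex) | [Cu]CC/C=C(\C)CC[C@H](CCO[Si](C)(C)C(C)(C)C)C(=C)CCC=C(C)C | intermediate
21 | [(1Z,5E,9R)-9-{2-[(tert-butyldimethylsilyl)oxy]ethyl}-2,6,14-trimethyl-10-methylidenepentadeca-1,5,13-trien-1-yl]copper (Cu on C7, cis to C9) | [Cu]/C=C(/C)CC/C=C(\C)CC[C@H](CCO[Si](C)(C)C(C)(C)C)C(=C)CCC=C(C)C | intermediate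
22 | lithium (hex-1-yn-1-yl)[(1Z,5E,9R)-9-{2-[(tert-butyldimethylsilyl)oxy]ethyl}-2,6,14-trimethyl-10-methylidenepentadeca-1,5,13-trien-1-yl]cuprate | [Li+].CCCCC#C[Cu-]/C=C(/C)CC/C=C(\C)CC[C@H](CCO[Si](C)(C)C(C)(C)C)C(=C)CCC=C(C)C | intermediate
23 | (3Z,7E,11R)-11-{2-[(tert-butyldimethylsilyl)oxy]ethyl}-4,8,16-trimethyl-12-methylideneheptadeca-3,7,15-trien-1-ol (C5 alcohol) | OCC/C=C(/C)CC/C=C(\C)CC[C@H](CCO[Si](C)(C)C(C)(C)C)C(=C)CCC=C(C)C | intermediate
24 | (3Z,7E,11R)-11-{2-[(tert-butyldimethylsilyl)oxy]ethyl}-1-iodo-4,8,16-trimethyl-12-methylideneheptadeca-3,7,15-triene | ICC/C=C(/C)CC/C=C(\C)CC[C@H](CCO[Si](C)(C)C(C)(C)C)C(=C)CCC=C(C)C | intermediate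
25 | (3R,6E,10Z)-13-iodo-6,10-dimethyl-3-(6-methylhepta-1,5-dien-2-yl)trideca-6,10-dien-1-ol | ICC/C=C(/C)CC/C=C(\C)CC[C@H](CCO)C(=C)CCC=C(C)C | intermediate
26 | (3R,6E,10Z)-13-iodo-6,10-dimethyl-3-(6-methylhepta-1,5-dien-2-yl)trideca-6,10-dienal | ICC/C=C(/C)CC/C=C(\C)CC[C@H](CC=O)C(=C)CCC=C(C)C | intermediate
27 | methyl (2Z,5R,8E,12Z)-2-bromo-15-iodo-8,12-dimethyl-5-(6-methylhepta-1,5-dien-2-yl)pentadeca-2,8,12-trienoate | ICC/C=C(/C)CC/C=C(\C)CC[C@H](C/C=C(\Br)C(=O)OC)C(=C)CCC=C(C)C | intermediate
28 | alkylzinc iodide of 27 (C5–ZnI in place of C5–I) | I[Zn]CC/C=C(/C)CC/C=C(\C)CC[C@H](C/C=C(\Br)C(=O)OC)C(=C)CCC=C(C)C | intermediate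
29 | methyl (1E,4R,7E,11Z)-7,11-dimethyl-4-(6-methylhepta-1,5-dien-2-yl)cyclotetradeca-1,7,11-triene-1-carboxylate (CNP0163659.1) | C=C(CCC=C(C)C)[C@H]1C/C=C(/C(=O)OC)CC/C=C(/C)CC/C=C(\C)CC1 | target

Total step count: 16. Longest linear sequence: 16 steps, from (R)-limonene 1 to target 29.

Steps most likely to fail

Step 11. The alkylcopper may decompose by β-hydride loss or be protonated before it adds to propyne, and the opening of oxirane by the alkenylcopper may be too slow, so that the simple protonated trisubstituted alkene is obtained. The fallback sets out from Grignard reagent 18 and returns at alcohol 23; it brings the Z alkene in ready-made and joins it at C8–C9 by sp3–sp2 coupling. Ethyltriphenylphosphonium iodide is deprotonated with n-BuLi to ethylidenetriphenylphosphorane F1, iodine converts this into (1-iodoethyl)triphenylphosphonium iodide F2, and NaN(SiMe3)2 gives (1-iodoethylidene)triphenylphosphorane F3. Stork–Zhao-type olefination of 3-[(4-methoxybenzyl)oxy]propanal with F3 (THF, −78 °C) should give 1-({[(3Z)-4-iodopent-3-en-1-yl]oxy}methyl)-4-methoxybenzene F4. Transmetalation of 18 with ZnBr2 gives the alkylzinc bromide F5, and Negishi coupling of F5 with F4 (PdCl2(dppf), THF, rt), which proceeds with retention at the alkenyl carbon, should give the 4-methoxybenzyl ether of alcohol 23 F6. DDQ in wet CH2Cl2 then removes the 4-methoxybenzyl group and gives 23.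

Step 16. Zinc may also attack the alkenyl bromide, and at the dilution needed the alkylzinc may be lost to protodezincation, β-hydride elimination or intermolecular coupling before the ring closes. The fallback sets out from iodide 24 and returns at target 29; it moves the ring closure to C3=C4. The sodium salt of trimethyl phosphonoacetate (NaH, THF/DMF, excess) is alkylated by 24 to give the C4 phosphonate TBS ether F7. HF·pyridine gives the phosphonate alcohol F8, and Dess–Martin oxidation gives the phosphonate aldehyde F9. An intramolecular Horner–Wadsworth–Emmons reaction under Masamune–Roush conditions (LiCl, DBU, MeCN, high dilution) should then close the 14-membered ring as the E enoate 29, the usual outcome for α-alkyl phosphonoacetates.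

Step 15. The ylide olefination may give too much of the E α-bromo enoate, and on long reaction times the ylide may be alkylated by the primary iodide. The fallback sets out from aldehyde 26 and returns at bromo enoate 27, and it makes no compound outside the compound list (F0). Aldehyde 26 is treated with methyl tribromoacetate and CrCl2 (divalent chromium) in THF at rt; this Reformatsky-type addition followed by stereoselective β-elimination is a known route to Z α-bromo acrylates, and primary alkyl iodides are inert to CrCl2 in THF without a cobalt catalyst.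

Further compounds
F1 | step 11 | ethylidenetriphenylphosphorane | CC=P(c1ccccc1)(c1ccccc1)c1ccccc1
F2 | step 11 | (1-iodoethyl)triphenylphosphonium iodide | CC(I)[P+](c1ccccc1)(c1ccccc1)c1ccccc1.[I-]
F3 | step 11 | (1-iodoethylidene)triphenylphosphorane | CC(I)=P(c1ccccc1)(c1ccccc1)c1ccccc1
F4 | step 11 | 1-({[(3Z)-4-iodopent-3-en-1-yl]oxy}methyl)-4-methoxybenzene | COc1ccc(COCC/C=C(/C)I)cc1
F5 | step 11 | [(3E,7R)-7-{2-[(tert-butyldimethylsilyl)oxy]ethyl}-4,12-dimethyl-8-methylidenetrideca-3,11-dien-1-yl]zinc bromide | Br[Zn]CC/C=C(\C)CC[C@H](CCO[Si](C)(C)C(C)(C)C)C(=C)CCC=C(C)C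
F6 | step 11 | 4-methoxybenzyl ether of alcohol 23 | COc1ccc(COCC/C=C(/C)CC/C=C(\C)CC[C@H](CCO[Si](C)(C)C(C)(C)C)C(=C)CCC=C(C)C)cc1
F7 | step 16 | methyl (5Z,9E,13R)-13-{2-[(tert-butyldimethylsilyl)oxy]ethyl}-2-(dimethoxyphosphoryl)-6,10,18-trimethyl-14-methylidenenonadeca-5,9,17-trienoate (C4 epimers) | COC(=O)C(CC/C=C(/C)CC/C=C(\C)CC[C@H](CCO[Si](C)(C)C(C)(C)C)C(=C)CCC=C(C)C)P(=O)(OC)OC
F8 | step 16 | methyl (5Z,9E,13R)-2-(dimethoxyphosphoryl)-13-(2-hydroxyethyl)-6,10,18-trimethyl-14-methylidenenonadeca-5,9,17-trienoate (C4 epimers) | COC(=O)C(CC/C=C(/C)CC/C=C(\C)CC[C@H](CCO)C(=C)CCC=C(C)C)P(=O)(OC)OC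
F9 | step 16 | methyl (5Z,9E,13R)-2-(dimethoxyphosphoryl)-6,10,18-trimethyl-14-methylidene-13-(2-oxoethyl)nonadeca-5,9,17-trienoate (C4 epimers) | COC(=O)C(CC/C=C(/C)CC/C=C(\C)CC[C@H](CC=O)C(=C)CCC=C(C)C)P(=O)(OC)OC
F0 | step 15 | none | none
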